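## Analysis of the target

Labdane numbering is used throughout: C1–C10 form the decalin, C11 and C12 the chain carbons, C13 and C14 the epoxide carbons, C15 the OCH2 carbon, C16 the methyl on C13, C17 the methyl on C8, C18/C19 the methyls on C4 and C20 the methyl on C10.

- **Ring system.** The target 13 is a trans-decalin (rings A and B) fused through C8–C9 to an eight-membered oxocane (ring C: C8–O–C15–C14–C13–C12–C11–C9), which carries a trisubstituted epoxide across C13–C14.
- **Decalin stereocentres.** C3 (R, equatorial bromine beside the C4 gem-dimethyl group), C5 (S), C8 (S), C9 (S) and C10 (R) show the pattern of an all-chair cyclization of an (E,E)-polyene. The ring fusion is trans, the C8 and C10 methyls are axial and syn, and the C8–O and C9–C11 bonds are both equatorial and gauche to each other.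
- **Absolute series.** As drawn, the decalin is antipodal to the sclareol series, so the common chiral-pool labdanes are of no use.
- **Epoxide.** C13 (S) and C14 (R) form a ring-cis epoxide (C12 and C15 on the same side), so it derives from a Z alkene held in ring C. Its oxygen lies on the ring face that, in a flat drawing of ring C, also carries the C8 methyl.
- **Sensitive groups.** The secondary bromide next to a quaternary carbon shifts on ionization and is lost to radicals and low-valent metals. The tertiary C8–O ether can ionize to a cation. The epoxide is acid-labile.
- **Difficulty.** A medium ring has to be closed onto a hindered tertiary oxygen. Any cationic activation of C8 or of the C13–C15 allyl unit favours the six-membered 8,13-ether or elimination. C3–Br must also be set enantioselectively.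
- **Feature the strategy rests on.** C15 is a CH2 between the ring oxygen and C14, and C14/C13 can be taken back to the 1,3-dicarbonyl level (C13 ketone, C15 carboxyl). The C8–O–C15 link then becomes an ester bond, which a ketene can form on a tertiary alcohol without any activating reagent.

## Retrosynthetic reasoning

**13 to 12 (C13–O and C14–O).** The epoxide is removed last, because it is the most acid-sensitive group and nothing after it needs to be done. The forward step must deliver oxygen to one face of the ring-held Z alkene of 12; the ring fixes the cis relationship of C12 and C15, so only the face has to be controlled.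

**12 to 10 through 11 (oxidation level of C15).** The C15 methylene is taken back to a lactone carbonyl. This turns the ether O–C15 bond into an ester bond, which is the condition for the key step. The forward reaction must remove one carbonyl oxygen from an unsaturated eight-membered lactone without opening the ring.

**10 to 8 through 9 (C13–C16).** The C13 methyl is cut off, which leaves a C13 ketone. The β-keto lactone 8 is the direct product of a ketene lactonization, and its enol derivative 9 can have only the ring-cis geometry, so the Z alkene of 10 comes for free. The forward reaction is an enol activation and a methyl transfer with retention.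

**8 to 6 through 7 (O–C15, the key disconnection).** The eight-membered ring is opened at the ester bond. The cut is made here and not at a C–C bond because it is the only ring bond whose formation needs no cation at C8 or C15 and no base strong enough to eliminate. The acylketene 7 acylates a tertiary hydroxyl on its own. The forward reaction must make the ketene from 6 by loss of its alkoxy group as the alcohol and must let the C8 hydroxyl capture it faster than a second molecule does.

**6 to 5 and 2 (C13–C14).** The β-keto ester is cut by a Claisen disconnection into the δ-lactone 5 and the enolate of 2. The lactone holds C8–O and C13 in one ring, so its opening frees the C8 hydroxyl and builds the keto ester in the same operation, with no protecting group.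

**5 to 3 (C3–Br, C4–C5, C9–C10, C8–O).** The bromo decalin lactone is unfolded to the acyclic triene ester 3. One bromonium-initiated cascade has to set C3, C5, C10, C9 and C8; the relative configuration follows from the E alkenes and chair folding, and the absolute configuration from the face of the first bromine transfer. The ester oxygen ends the cascade, so the lactone needed for the next step is formed directly.

**3 to 1 and 2 (C11–C12).** The triene ester is cut between the allylic carbon and the acetate carbon. Both pieces are commercial, and the alkylation leaves the two E alkenes of 1 untouched.

## Alternatives that were turned down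

**Alternative 1: ring-closing metathesis at C11=C12 with the epoxide in place.**
- Disconnection: ring C is cut at C11=C12 of A1 (11,12-didehydro-13). A1 comes from diene A2, which has a vinyl group on C9 and a vinyl group on the finished C13 epoxide carbon, joined to C8 through the O–C15 ether.
- Forward key step: the second-generation Grubbs catalyst (H2IMes)(PCy3)Cl2Ru=CHPh closes the ring to A1; diimide would then saturate C11=C12.
- For it: the epoxide configuration is set in an acyclic piece by a reagent-controlled asymmetric epoxidation. On this point it is stronger than the chosen route, which relies on the ring conformation. The closure is neutral and convergent.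
- Against it: A2 needs O-alkylation of the hindered C8 alkoxide at a primary carbon next to an epoxide, where epoxide opening and elimination compete. The C9 vinyl group calls for a cyclization product one carbon shorter and extra redox and olefination steps. Both vinyl groups sit on crowded carbons, so initiation is slow and dimerization competes. A1 is a vinyl epoxide, labile to ruthenium hydrides and acid, and its saturation must spare the allylic C–O bonds and the C3 bromide.
- Comparison: the chosen route closes the ring by heat alone on a molecule that has no epoxide yet, and reaches its precursor in three steps. It gives up the early, reagent-controlled epoxide.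

**Alternative 2: dibromocarbene ring expansion of an oxepine.**
- Disconnection: C13–C14 and C14–C15 are cut, so that C14 is a carbene carbon inserted into the C15=C13 enol ether of the seven-membered A4.
- Forward key step: CHBr3/KOtBu gives the dibromocyclopropane; K2CO3 in hot methanol opens it with loss of bromide and methanol capture at C15 to give A3.
- For it: the eight-membered ring arises by ring expansion, which is unimolecular, needs no dilution and can give only the ring-cis alkene. On reliability of ring formation it is at least equal to the chosen route.
- Against it: A3 carries a vinyl bromide at C14 and a methoxy acetal at C15 that both have to be removed. The vinyl C–Br must be reduced at a hindered position in the presence of the secondary C3 bromide. Removal of the acetal passes through the same allyl oxocarbenium ion as step 8 of the chosen route, so nothing is gained there. A4 is an acid-labile enol ether of a tertiary oxygen and needs a seven-membered ring closure of its own.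
- Comparison: three operations follow the ring formation instead of five, but a further ring synthesis precedes it. The chosen route has no halogen chemoselectivity problem.

**Alternative 3: acetal–vinylsilane Prins closure at C14–C15.**
- Disconnection: C14–C15 of A5, which is the same oxocene as compound 12, is cut back to A6, the C8 methoxymethyl ether with a (Z)-vinylsilane at C13=C14.
- Forward key step: SnCl4 ionizes the acetal to the oxocarbenium ion at C15, C14 attacks ipso, and loss of the silyl group leaves the C13=C14 alkene.
- For it: it reaches 12 directly in the ring-forming step. On step economy after the ring closure it is stronger by four steps. The alkene geometry is set by the vinylsilane.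
- Against it: SnCl4 has to ionize the CH2–OMe bond of an acetal on a tertiary oxygen while the C8–O bond can also break to the C8 cation. The cationic eight-membered closure must outrun protodesilylation and intermolecular reaction. A6 needs a stereodefined trisubstituted vinylsilane chain and acetalization of a hindered tertiary alcohol, so several steps precede the key step.
- Comparison: the chosen strategy offers a ring closure without Lewis acid, in which the reactive intermediate forms reversibly, and a precursor three steps from commercial materials. Both routes share the final epoxidation and its facial question.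

Key step: step 4

Remark on the chemistry: in step 2 the catalyst antipode is taken to be the one that delivers bromine to the alkene face giving (3R); the mirror-image catalyst is used if the sense proves opposite.

## Route

**Step 1**
Reactants: 1 (2E,6E)-farnesyl bromide; 2 tert-butyl acetate
Product: 3 tert-butyl (4E,8E)-5,9,13-trimethyltetradeca-4,8,12-trienoate
Conditions: LiN(iPr)2, THF, −78 °C; then 1, DMPU, −78 → 0 °C
Reagents that add atoms: none
Why: Ester enolate alkylation (SN2) at the primary allylic bromide forms C11–C12; both trisubstituted alkenes keep their E geometry and no stereocentre is involved.

**Step 2**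
Reactants: 3 tert-butyl (4E,8E)-5,9,13-trimethyltetradeca-4,8,12-trienoate
Product: 5 bromo δ-lactone (3-bromo-8,13-epoxy-14,15,16-trinorlabdan-13-one; equatorial Br; trans-decalin; C3/C5/C8/C9/C10 as in the target), via partially cyclized bromo olefin ester 4 (not isolated)
Conditions: (S)-3,3'-bis(2,4,6-triisopropylphenyl)-1,1'-binaphthyl-2,2'-diyl N-triflyl thiophosphoramide, (ArO)2P(=S)NHSO2CF3 (10 mol%), 1,3-dibromo-5,5-dimethylhydantoin, toluene/CH2Cl2, −90 °C; then ClSO3H, 2-nitropropane, −78 °C
Reagents that add atoms: 1,3-dibromo-5,5-dimethylhydantoin, CC1(C)N(Br)C(=O)N(Br)C1=O
Why: Enantioselective bromonium-initiated polyene cyclization; the Lewis-base-activated bromine is transferred to one face of the terminal alkene (sets C3), and chair–chair folding of the E,E-triene with anti addition across each alkene sets C5, C10, C9 and C8 relative to C3, with bromine equatorial. The ester carbonyl oxygen captures the C8 cation from the equatorial side and loses 2-methylpropene to give the lactone. Material that stops by proton loss after rings A and B (typified by 4) is reprotonated by ClSO3H and converges on 5, as in acid-promoted lactonizing cyclizations of farnesyl-type acids and esters.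

**Step 3**
Reactants: 5 bromo δ-lactone; 2 tert-butyl acetate
Product: 6 tert-butyl 3-bromo-8-hydroxy-13-oxo-16-norlabdan-15-oate (β-keto tert-butyl ester of the bromo decalinol)
Conditions: 2 (3 equiv), LiN(iPr)2, THF, −78 °C; then 5, −78 → −30 °C; H2O work-up
Reagents that add atoms: none
Why: Claisen-type acylation of the lithium enolate of 2 by the lactone forms C13–C14 and frees the C8 hydroxyl; the product leaves as its β-keto ester enolate, which blocks a second addition. The equatorial C3 bromide has no anti-periplanar hydrogen, so E2 does not compete. 6 may sit partly as its six-membered hemiketal, a ring–chain tautomer that reopens on heating.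

**Step 4**
Reactants: 6 tert-butyl 3-bromo-8-hydroxy-13-oxo-16-norlabdan-15-oate
Product: 8 eight-membered β-keto lactone (3-bromo-8,15-epoxy-16-norlabdane-13,15-dione), via acylketene 7 (not isolated)
Conditions: toluene, 110 °C, syringe-pump addition over 10 h to ≤1 mM, N2 sweep, condensate returned through 4 Å sieves
Reagents that add atoms: none
Why: On heating, the enol form of 6 loses tert-butanol through a six-membered pseudopericyclic transition state to give acylketene 7; the C8 hydroxyl then adds to the ketene carbon C15 while its proton passes to the C13 carbonyl oxygen, and the enol formed tautomerizes to 8. The closest known reaction type is the thermal transacetoacetylation of hindered alcohols by tert-butyl β-keto esters and its intramolecular form, acylketene macrolactonization. The one ring formed is the eight-membered lactone, closed through the O–C15 bond in what is formally an 8-exo-dig attack on the ketene C=O. No stereocentre is made or touched, and C8 keeps its configuration because its C–O bond is never broken. The step needs intramolecular capture to outrun ketene dimerization and re-addition of tert-butanol; slow addition to high dilution and removal of the alcohol from the refluxing solvent should secure this. It also needs the tertiary hydroxyl to be acylated without ionizing, which the neutral, reagent-free ketene ensures. The equatorial C8–O and C9–C11 bonds hold the hydroxyl gauche to a chain with only three freely rotating bonds and two sp2/sp carbons, which lowers the entropic and transannular cost of the medium ring. The hemiketal form of 6 is a reversible resting state that drains through the open form as 7 is consumed.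

**Step 5**
Reactants: 8 eight-membered β-keto lactone
Product: 9 C13 diethyl enol phosphate of 8 (C13=C14 in the ring; C12 and C15 cis; E by CIP only because the phosphate oxygen outranks C12)
Conditions: NaH, THF, 0 °C; then ClP(O)(OEt)2, 0 °C → rt
Reagents that add atoms: diethyl chlorophosphate, CCOP(=O)(Cl)OCC
Why: Deprotonation at C14 between the two carbonyls and O-phosphorylation of the ketone enolate, a standard β-keto ester enol phosphate formation; the eight-membered ring allows only the ring-cis enol, so the geometry is not in question.

**Step 6**
Reactants: 9 C13 diethyl enol phosphate
Product: 10 3-bromo-8,15-epoxylabd-13Z-en-15-one (unsaturated eight-membered lactone with the C13 methyl)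
Conditions: Me2CuLi (from MeLi, CuI), Et2O, −78 → −30 °C
Reagents that add atoms: lithium dimethylcuprate, [Li+].C[Cu-]C
Why: Cuprate addition–elimination on a β-phosphoryloxy enoate replaces phosphate by methyl with retention, and the ring in any case allows only the Z alkene. The hindered equatorial secondary bromide and the β,β-disubstituted enoate product should be inert to the cuprate at low temperature.

**Step 7**
Reactants: 10 3-bromo-8,15-epoxylabd-13Z-en-15-one
Product: 11 15-acetoxy-3-bromo-8,15-epoxylabd-13Z-ene (α-acetoxy ether; mixture of C15 epimers)
Conditions: iBu2AlH, CH2Cl2, −78 °C; then pyridine, 4-(dimethylamino)pyridine, Ac2O, −78 → 0 °C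
Reagents that add atoms: acetic anhydride, CC(=O)OC(C)=O
Why: Reductive acetylation: 1,2-hydride addition to the lactone gives an aluminium hemiacetal that is acetylated in the cold before it can collapse, so the ring cannot open to the hydroxy enal. The new C15 centre is formed without control and is removed in step 8.

**Step 8**
Reactants: 11 15-acetoxy-3-bromo-8,15-epoxylabd-13Z-ene
Product: 12 3-bromo-8,15-epoxylabd-13Z-ene (oxocene; cyclic allyl ether)
Conditions: Et3SiH, BF3·OEt2, CH2Cl2, −78 °C
Reagents that add atoms: none
Why: Lewis-acid ionization of the acetate gives the ring allyl oxocarbenium ion, which the silane reduces at the carbon next to oxygen (C15), as in Ferrier-type reductions of unsaturated glycosyl acetates. The low temperature and excess silane are there to outrun C8–O heterolysis.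

**Step 9**
Reactants: 12 3-bromo-8,15-epoxylabd-13Z-ene
Product: 13 target, (3R,5S,8S,9S,10R,13S,14R)-3-bromo-8,15:13,14-diepoxylabdane
Conditions: dimethyldioxirane (acetone solution), CH2Cl2, −20 → 0 °C
Reagents that add atoms: dimethyldioxirane, CC1(C)OO1
Why: Concerted syn oxygen transfer from the dioxirane sets C13 and C14 together and keeps C12 and C15 cis; neutral conditions protect the epoxide and the tertiary ether. In the ring conformer that keeps O–C15 anti to the axial C8 methyl and C12 anti to C10, the alkene hangs on the side of the axial C9 hydrogen, and its outward face is the one that should give the (13S,14R) epoxide by peripheral attack.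

## Compound list

1 | (2E,6E)-farnesyl bromide | CC(C)=CCC/C(C)=C/CC/C(C)=C/CBr | starting material
2 | tert-butyl acetate | CC(=O)OC(C)(C)C | starting material
3 | tert-butyl (4E,8E)-5,9,13-trimethyltetradeca-4,8,12-trienoate | CC(C)=CCC/C(C)=C/CC/C(C)=C/CCC(=O)OC(C)(C)C | intermediate
4 | partially cyclized bromo olefin ester (rings A and B closed, 8(17)-ene shown as representative; C3, C5, C9, C10 as in 5) | CC1(C)[C@H](Br)CC[C@]2(C)[C@@H]1CCC(=C)[C@H]2CCC(=O)OC(C)(C)C | intermediate
5 | bromo δ-lactone, 3-bromo-8,13-epoxy-14,15,16-trinorlabdan-13-one | CC1(C)[C@H](Br)CC[C@]2(C)[C@@H]1CC[C@]1(C)OC(=O)CC[C@@H]21 | intermediate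
6 | tert-butyl 3-bromo-8-hydroxy-13-oxo-16-norlabdan-15-oate | CC1(C)[C@H](Br)CC[C@]2(C)[C@@H]1CC[C@](C)(O)[C@H]2CCC(=O)CC(=O)OC(C)(C)C | intermediate
7 | acylketene at C15 (C13 ketone, free C8 hydroxyl) | CC1(C)[C@H](Br)CC[C@]2(C)[C@@H]1CC[C@](C)(O)[C@H]2CCC(=O)C=C=O | intermediate
8 | eight-membered β-keto lactone, 3-bromo-8,15-epoxy-16-norlabdane-13,15-dione | CC1(C)[C@H](Br)CC[C@]2(C)[C@@H]1CC[C@]1(C)OC(=O)CC(=O)CC[C@@H]21 | intermediate
9 | C13 diethyl enol phosphate of 8 (ring-cis C13=C14) | CC1(C)[C@H](Br)CC[C@]2(C)[C@@H]1CC[C@]1(C)OC(=O)/C=C(OP(=O)(OCC)OCC)\CC[C@@H]21 | intermediate
10 | 3-bromo-8,15-epoxylabd-13Z-en-15-one | CC1(C)[C@H](Br)CC[C@]2(C)[C@@H]1CC[C@]1(C)OC(=O)/C=C(C)\CC[C@@H]21 | intermediate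
11 | 15-acetoxy-3-bromo-8,15-epoxylabd-13Z-ene (C15 epimers) | CC1(C)[C@H](Br)CC[C@]2(C)[C@@H]1CC[C@]1(C)OC(OC(C)=O)/C=C(C)\CC[C@@H]21 | intermediate
12 | 3-bromo-8,15-epoxylabd-13Z-ene | CC1(C)[C@H](Br)CC[C@]2(C)[C@@H]1CC[C@]1(C)OC/C=C(C)\CC[C@@H]21 | intermediate
13 | (3R,5S,8S,9S,10R,13S,14R)-3-bromo-8,15:13,14-diepoxylabdane | CC1(C)[C@H](Br)CC[C@]2(C)[C@@H]1CC[C@]1(C)OC[C@H]3O[C@@]3(C)CC[C@@H]21 | target

## Step count and least certain steps

Total step count: 9. Longest linear sequence: 9 steps (1 to 13).

**Step 4 (key step).**
- What may go wrong: the six-membered hemiketal of 6 may dehydrate irreversibly to a cyclic vinylogous carbonate instead of reopening. Product 8 is itself a tertiary-alkyl β-keto ester, so it can revert to 7 on long heating, which exposes the material to ketene dimerization. Traces of water would hydrolyse 7, and decarboxylation to the methyl ketone would follow.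
- Fallback: it sets out from 5 and returns at 8, and it closes the ring at room temperature by thiophilic metal activation instead of heat. The lactone 5 would be opened with the lithium enolate of S-tert-butyl thioacetate to the S-tert-butyl β-keto thioester F1. F1 would be lactonized with AgOCOCF3 (monovalent silver) and Na2HPO4 in THF at 20 °C under high dilution, where 8 cannot revert.

**Step 2.**
- What may go wrong: enantioselectivity may be eroded, or bromine transfer may go to an internal alkene, because the triene and its ester terminus lie outside the substrates on which such catalysts are established. Ring closure of the partially cyclized material under acid may be incomplete or may epimerize C8.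
- Fallback: it sets out from 3 and returns at 5, and it separates the asymmetric cyclization from the halogenation. Hg(OTf)2 (divalent mercury) with C2-symmetric 2,2'-(propane-2,2-diyl)bis[4-phenyl-4,5-dihydrooxazole] (one enantiomer, whichever gives 3R) would induce the cyclization, and aqueous NaBr would give the organomercury bromide lactone F2. Br2/LiBr in pyridine would then replace mercury by bromine with retention.

**Step 9.**
- What may go wrong: facial selectivity may be poor or reversed if a second ring conformer of 12 reacts, since the prediction rests on a conformational argument only.
- Fallback: it sets out from 12 and returns at 13, and it places oxygen on the face opposite to the one the electrophile attacks. NBS in aqueous THF would give the bromohydrin F3 (bromine at C14 on the accessible face, water at the tertiary C13 from the other). K2CO3 in methanol would close the epoxide with inversion at C14. This pair of steps is used if direct epoxidation favours the wrong face.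

**Step 7.**
- What may go wrong: the aluminium hemiacetal of a strained lactone of a tertiary alcohol may collapse before it is acetylated. Over-reduction or oxa-Michael closure of the opened hydroxy enal to a six-membered ether would follow.
- Fallback: it sets out from 10 and returns at 12, and it accepts the ring opening instead of suppressing it. Excess iBu2AlH would give the diol F5, and MnO2 would oxidize the allylic alcohol to the hydroxy enal F6. Reductive etherification with Et3SiH and TMSOTf at −78 °C would then close ring C directly to 12.

**Step 6.**
- What may go wrong: methyl transfer to the ring-held enol phosphate may be slow, and competing reduction or attack at the lactone or at the C3 bromide may take over when the mixture is warmed.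
- Fallback: it sets out from 8 and returns at 10, and it replaces the cuprate by a cross-coupling. NaH and PhNTf2 would give the enol triflate F4. Suzuki methylation with trimethylboroxine, PdCl2[1,1'-bis(diphenylphosphino)ferrocene] and K3PO4 in dioxane would then give 10; the zerovalent palladium formed in the flask inserts into the vinyl C–O bond far faster than into the hindered alkyl C–Br bond.

## Further compounds

F1 | step 4 | S-tert-butyl 3-bromo-8-hydroxy-13-oxo-16-norlabdane-15-thioate | CC1(C)[C@H](Br)CC[C@]2(C)[C@@H]1CC[C@](C)(O)[C@H]2CCC(=O)CC(=O)SC(C)(C)C
F2 | step 2 | 3-(bromomercurio)-8,13-epoxy-14,15,16-trinorlabdan-13-one | CC1(C)[C@H]([Hg]Br)CC[C@]2(C)[C@@H]1CC[C@]1(C)OC(=O)CC[C@@H]21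
F3 | step 9 | 3,14-dibromo-8,15-epoxylabdan-13-ol (bromohydrin, Br and OH anti) | CC1(C)[C@H](Br)CC[C@]2(C)[C@@H]1CC[C@]1(C)OC[C@H](Br)[C@@](C)(O)CC[C@@H]21
F4 | step 6 | C13 enol triflate of 8 (ring-cis C13=C14) | CC1(C)[C@H](Br)CC[C@]2(C)[C@@H]1CC[C@]1(C)OC(=O)/C=C(OS(=O)(=O)C(F)(F)F)\CC[C@@H]21
F5 | step 7 | 3-bromolabd-13Z-ene-8,15-diol | CC1(C)[C@H](Br)CC[C@]2(C)[C@@H]1CC[C@](C)(O)[C@H]2CC/C(C)=C\CO
F6 | step 7 | 3-bromo-8-hydroxylabd-13Z-en-15-al | CC1(C)[C@H](Br)CC[C@]2(C)[C@@H]1CC[C@](C)(O)[C@H]2CC/C(C)=C\C=O
A1 | alternative 1 | 11,12-didehydro target (3-bromo-8,15:13,14-diepoxylabd-11Z-ene) | CC1(C)[C@H](Br)CC[C@]2(C)[C@@H]1CC[C@]1(C)OC[C@H]3O[C@@]3(C)/C=C\[C@@H]21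
A2 | alternative 1 | metathesis diene (C9 vinyl; C8 ether of the epoxy alcohol bearing a vinyl group on C13) | CC1(C)[C@H](Br)CC[C@]2(C)[C@@H]1CC[C@](C)(OC[C@H]1O[C@@]1(C)C=C)[C@H]2C=C
A3 | alternative 2 | 14-bromo-15-methoxy oxocene (one C15 anomer) | CC1(C)[C@H](Br)CC[C@]2(C)[C@@H]1CC[C@]1(C)O[C@@H](OC)/C(Br)=C(C)\CC[C@@H]21
A4 | alternative 2 | seven-membered C15=C13 enol ether (oxepine) | CC1(C)[C@H](Br)CC[C@]2(C)[C@@H]1CC[C@]1(C)OC=C(C)CC[C@@H]21
A5 | alternative 3 | bromo oxocene, identical with compound 12 | CC1(C)[C@H](Br)CC[C@]2(C)[C@@H]1CC[C@]1(C)OC/C=C(C)\CC[C@@H]21
A6 | alternative 3 | C8 methoxymethyl ether with (Z)-vinylsilane at C13=C14 | CC1(C)[C@H](Br)CC[C@]2(C)[C@@H]1CC[C@](C)(OCOC)[C@H]2CC/C(C)=C\[Si](C)(C)C
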